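The constants used here are invented; the flask was simulated.

5 questions stand here: which set-up gives the most left-handed product, and how much each of the 4 gives.

in all of them: left-handed substrate 26 mM; precatalyst 0.65 mM; right-handed substrate 26 mM
- east: partner 52.0 mM; a single well-mixed tank run continuously and read at steady state, 4.50 h in it on average
- south: partner 52.0 mM; everything together in a closed stirred flask, run for 1.5 h; time 1.5 h
- north-west: partner 52.0 mM (fed, over 1.20 h); a stirred flask in which partner is dosed at a steady rate over 1.20 h without added volume, worked up at 1.5 h; time 1.5 h
- north-east: partner 52.0 mM; a single well-mixed tank run continuously and read at steady state, 1.5 h in it on average

1. the set-up with the highest amount of left-handed product at the outlet or at the end, in percent of the left-handed substrate and right-handed substrate together put in ("none" if the first two lie within 2 percentage points) (east / south / north-west / north-east / none)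
2. amount of left-handed product at the outlet or at the end, in percent of the left-handed substrate and right-handed substrate together put in, east
3. amount of left-handed product at the outlet or at the end, in percent of the left-handed substrate and right-handed substrate together put in, south
4. amount of left-handed product at the outlet or at the end, in percent of the left-handed substrate and right-handed substrate together put in, north-west
5. amount of left-handed product at the outlet or at the end, in percent of the left-handed substrate and right-handed substrate together put in, north-east

- catalyst is single-handed; left-handed substrate and right-handed substrate are mirror images of each other, charged as a racemate, each of them at the stated concentration
- the stated concentrations are those of everything mixed, before any reaction; amounts are the same in each set-up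
- the feed brings no volume worth counting
- run time (south): 1.5 h

    partner + catalyst + left-handed substrate → catalyst + left-handed product (k1 = 410 L² mol⁻² min⁻¹)
    partner + catalyst + right-handed substrate → catalyst + right-handed product (k2 = 180 L² mol⁻² min⁻¹)
    left-handed substrate ⇌ right-handed substrate (k3 = 0.13 min⁻¹)
    partner + precatalyst → catalyst + spent reagent (k4 = 0.091 L mol⁻¹ min⁻¹)

I follow one substrate molecule through its forks.

1. A substrate molecule flips to its mirror form at 0.13 min⁻¹, and it is captured at 0.0139 min⁻¹ even with the whole precatalyst charge active. Flipping is faster, so the two substrates stay nearly equal. At capture the molecule goes left with a share σ, the left constant over the sum of both, 69.5%. The ratio of the two constants is the selectivity factor. The yield asked for is σ times the conversion x.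

2. Capture needs catalyst, and partner makes it from precatalyst at a rate a, the activation constant times the partner charge, 0.00473 min⁻¹. That half-life of 2.44 h is longer than the 1.5 h run, so the catalyst concentration C climbs slowly from zero. I hold partner at its charge here, which overstates every figure a little.

3. Partner and the two substrates together are charged equally, so they fall together. In a closed flask x/(one − x) then equals W, the working dose: the mean of the two capture constants, 295 L² mol⁻² min⁻¹, times the partner charge, times the area under C against time. For south, W is 0.167, which gives 9.93%.

4. In north-west, partner arrives steadily over 1.20 h. Activation and capture both feel it: partner rises with time during the feed, C climbs about as the square of time then and about in a straight line afterwards, and adding up the two stretches gives a late start. The flask runs like south read at θ = 0.900 h. Its working dose is 0.0633, which gives 4.14%.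

5. A tank holds C steady at the precatalyst charge times aτ/(one + aτ), where τ is the mean residence time, and x equals W times (one − x) squared, with W now the mean constant times the partner charge times τ times C. East has W = 1.51, so x = 45.3% and the yield is 31.4%. North-east has W = 0.268, so x = 18.0% and the yield is 12.5%.

My choice is east.

The forecast also says east, with 28% for east, 9.3% for south, 4.1% for north-west and 11.4% for north-east, on the grounds that “That conversion is limited by slow catalyst activation”. Its tank figures stand below mine.

The simulation gives east, with 28.1% for east, 9.67% for south, 4.07% for north-west and 11.3% for north-east.

In north-west the two products together stand at 5.86%, which reads back as a working dose of 0.0623, beside my 0.0633. The neighbouring flask is north-west with 1.6 mM of precatalyst instead of 0.65 mM. In my reckoning the dose goes with the precatalyst charge, so the reading becomes 0.153, and σ turns that into 9.22% of left-handed product. That neighbouring flask gives 9.04%.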